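**Retrosynthetic overview**
- Target ⇐ neutral Pd-catalysed removal of six allyl groups ⇐ Steglich ester bond between an (E)-cinnamic acid (rings B and C) and an (R)-aryl-lactate alcohol (ring A).
- (R)-Alcohol ⇐ D-lactate dehydrogenase reduction of 3,4-dihydroxyphenylpyruvic acid ⇐ Erlenmeyer azlactone from 3,4-dihydroxybenzaldehyde and N-acetylglycine.
- Cinnamic acid ⇐ Knoevenagel–Doebner on the ring B aldehyde ⇐ (Z)-α-aryloxyacrylate by aldol addition/E1cB dehydration of a ring B aryloxyacetate with the ring C aldehyde.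
- Ring B aryloxyacetate ⇐ methyl bromoacetate + 3-allyloxy-4-hydroxybenzaldehyde, obtained by 4-O-PMB differentiation of the catechol.
- No ring is formed: all three benzene rings are bought as 3,4-dihydroxybenzaldehyde.

Assumption: the two enzymes are used as purchased or recombinantly expressed catalyst preparations and are not counted as starting materials.

**Route**

Step 1
Reactants: 1 3,4-dihydroxybenzaldehyde
Product: 2 3,4-bis(allyloxy)benzaldehyde
Conditions: allyl bromide (2.5 equiv), K2CO3 (3 equiv), DMF, 50 °C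
Reagents that add atoms: allyl bromide, C=CCBr
Why: Double Williamson etherification of the catechol; the allyl ethers survive every later base, enolate and acid step and leave only under palladium catalysis at the end.

Step 2
Reactants: 1 3,4-dihydroxybenzaldehyde; 3 N-acetylglycine
Product: 6 (Z)-4-(3,4-diacetoxybenzylidene)-2-methyloxazol-5(4H)-one, via aldehyde diacetate 4 (not isolated), via 2-methyloxazol-5(4H)-one 5 (not isolated)
Conditions: Ac2O, NaOAc, 120 °C, 4 h; ice-water
Reagents that add atoms: acetic anhydride, CC(=O)OC(C)=O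
Why: Erlenmeyer–Plöchl azlactone synthesis, in which Ac2O acetylates both phenols and cyclodehydrates N-acetylglycine, whose C4 carbanion condenses with the aldehyde to the favoured Z-benzylidene azlactone.

Step 3
Reactants: 6 (Z)-4-(3,4-diacetoxybenzylidene)-2-methyloxazol-5(4H)-one
Product: 8 3-(3,4-dihydroxyphenyl)-2-oxopropanoic acid, via acetamidoacrylic acid 7 (not isolated)
Conditions: 3 M HCl (aq), reflux, N2, 6 h; crystallise at 4 °C
Reagents that add atoms: water, O
Why: Acid hydrolysis opens the azlactone, cleaves the aryl acetates and hydrolyses the enamide to the arylpyruvic acid, which crystallises (largely as its enol) from the acid.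

Step 4
Reactants: 8 3-(3,4-dihydroxyphenyl)-2-oxopropanoic acid
Product: 9 (R)-3-(3,4-dihydroxyphenyl)-2-hydroxypropanoic acid ((R)-danshensu)
Conditions: D-lactate dehydrogenase, NAD+ (cat.), formate dehydrogenase, HCO2Na, KH2PO4/K2HPO4 buffer pH 6.5, 30 °C, N2; then HCl to pH 2, EtOAc
Reagents that add atoms: none
Why: Enzymatic asymmetric ketone reduction by an NADH-dependent D-lactate dehydrogenase (ketoreductase-class oxidoreductase) delivers hydride to the si face of the 2-oxo group and sets the only stereocentre as R, while formate dehydrogenase regenerates NADH from formate.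

Step 5
Reactants: 9 (R)-3-(3,4-dihydroxyphenyl)-2-hydroxypropanoic acid
Product: 10 allyl (R)-3-[3,4-bis(allyloxy)phenyl]-2-hydroxypropanoate
Conditions: allyl bromide (3.5 equiv), K2CO3 (3.3 equiv), DMF, 0 °C to rt, N2
Reagents that add atoms: allyl bromide, C=CCBr
Why: Williamson O-alkylation under carbonate conditions allylates the carboxylate and both phenoxides but not the non-acidic secondary alcohol, and leaves the stereocentre untouched (ee checked by chiral HPLC).

Step 6
Reactants: 1 3,4-dihydroxybenzaldehyde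
Product: 11 3-hydroxy-4-[(4-methoxybenzyl)oxy]benzaldehyde
Conditions: 4-methoxybenzyl chloride (1.1 equiv), NaHCO3 (1.3 equiv), NaI (0.3 equiv), DMF, 40 °C
Reagents that add atoms: 4-methoxybenzyl chloride, COc1ccc(CCl)cc1
Why: Regioselective Williamson etherification, because the 4-OH para to the formyl group is the more acidic phenol and the weak base NaHCO3 ionises and alkylates only that position.

Step 7
Reactants: 11 3-hydroxy-4-[(4-methoxybenzyl)oxy]benzaldehyde
Product: 12 3-(allyloxy)-4-[(4-methoxybenzyl)oxy]benzaldehyde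
Conditions: allyl bromide (1.3 equiv), K2CO3 (1.5 equiv), DMF, rt
Reagents that add atoms: allyl bromide, C=CCBr
Why: Williamson etherification of the remaining 3-OH.

Step 8
Reactants: 12 3-(allyloxy)-4-[(4-methoxybenzyl)oxy]benzaldehyde
Product: 13 3-(allyloxy)-4-hydroxybenzaldehyde
Conditions: TFA (10% v/v), anisole (5 equiv), CH2Cl2, 0 °C, 30 min
Reagents that add atoms: none
Why: Acidolysis of the 4-methoxybenzyl aryl ether with anisole as Friedel–Crafts cation trap frees the 4-OH, while the allyl ether and the aldehyde are inert to cold TFA.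

Step 9
Reactants: 13 3-(allyloxy)-4-hydroxybenzaldehyde; 14 methyl bromoacetate
Product: 15 methyl 2-[2-(allyloxy)-4-formylphenoxy]acetate
Conditions: K2CO3 (1.5 equiv), acetone, reflux, 4 h
Reagents that add atoms: none
Why: Williamson etherification of the phenoxide with the reactive α-bromo ester installs the aryl–O–C bond of the future enol ether and the methyl ester that is kept to the end.

Step 10
Reactants: 15 methyl 2-[2-(allyloxy)-4-formylphenoxy]acetate
Product: 16 methyl 2-[2-(allyloxy)-4-(1,3-dioxolan-2-yl)phenoxy]acetate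
Conditions: 1,2-bis(trimethylsilyloxy)ethane (1.5 equiv), TMSOTf (5 mol%), CH2Cl2, −78 to −20 °C; pyridine quench
Reagents that add atoms: 1,2-bis(trimethylsilyloxy)ethane, C[Si](C)(C)OCCO[Si](C)(C)C
Why: Noyori acetalisation under aprotic TMSOTf catalysis masks the aldehyde, which would otherwise react with the ester enolate of the next step, without transesterifying the methyl ester.

Step 11
Reactants: 16 methyl 2-[2-(allyloxy)-4-(1,3-dioxolan-2-yl)phenoxy]acetate; 2 3,4-bis(allyloxy)benzaldehyde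
Product: 18 methyl 2-[2-(allyloxy)-4-(1,3-dioxolan-2-yl)phenoxy]-3-[3,4-bis(allyloxy)phenyl]-3-hydroxypropanoate, via lithium enolate 17 (not isolated)
Conditions: LiN(iPr)2 (1.1 equiv), THF, −78 °C, 30 min; then 2, −78 °C, 1 h; AcOH (1.2 equiv) at −78 °C
Reagents that add atoms: none
Why: Directed aldol addition of the kinetically formed lithium aryloxyacetate enolate to a non-enolisable aldehyde at −78 °C; the two new stereocentres form unselectively (syn/anti mixture of racemates) and are erased in step 12.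

Step 12
Reactants: 18 methyl 2-[2-(allyloxy)-4-(1,3-dioxolan-2-yl)phenoxy]-3-[3,4-bis(allyloxy)phenyl]-3-hydroxypropanoate
Product: 20 methyl (Z)-2-[2-(allyloxy)-4-(1,3-dioxolan-2-yl)phenoxy]-3-[3,4-bis(allyloxy)phenyl]acrylate, via mesylate 19 (not isolated)
Conditions: MsCl (1.5 equiv), Et3N (3 equiv), CH2Cl2, 0 °C; then DBU (3 equiv), 0 °C to rt
Reagents that add atoms: none
Why: Mesylation followed by DBU-promoted E1cB elimination through the ester enolate gives the conjugated α-aryloxycinnamate, the Z isomer (ester trans to the β-aryl group) being thermodynamically preferred and purified by chromatography.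

Step 13
Reactants: 20 methyl (Z)-2-[2-(allyloxy)-4-(1,3-dioxolan-2-yl)phenoxy]-3-[3,4-bis(allyloxy)phenyl]acrylate
Product: 21 methyl (Z)-2-[2-(allyloxy)-4-formylphenoxy]-3-[3,4-bis(allyloxy)phenyl]acrylate
Conditions: 1 M HCl (aq)/THF 1:4, rt, 2 h
Reagents that add atoms: water, O
Why: Mild acid-catalysed acetal hydrolysis; the electron-poor α-aryloxyacrylate enol ether, the methyl ester and the allyl ethers are stable to dilute acid at room temperature.

Step 14
Reactants: 21 methyl (Z)-2-[2-(allyloxy)-4-formylphenoxy]-3-[3,4-bis(allyloxy)phenyl]acrylate; 22 malonic acid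
Product: 24 (E)-3-[3-(allyloxy)-4-({(Z)-1-[3,4-bis(allyloxy)phenyl]-3-methoxy-3-oxoprop-1-en-2-yl}oxy)phenyl]acrylic acid, via arylidenemalonic acid 23 (not isolated)
Conditions: malonic acid (3 equiv), pyridine, piperidine (0.1 equiv), 85 °C, 4 h; cold 2 M HCl
Reagents that add atoms: none
Why: Knoevenagel–Doebner condensation with decarboxylation gives the E-cinnamic acid directly, and pyridine/piperidine do not attack the methyl ester or the trisubstituted acrylate.

Step 15
Reactants: 24 (E)-3-[3-(allyloxy)-4-({(Z)-1-[3,4-bis(allyloxy)phenyl]-3-methoxy-3-oxoprop-1-en-2-yl}oxy)phenyl]acrylic acid; 10 allyl (R)-3-[3,4-bis(allyloxy)phenyl]-2-hydroxypropanoate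
Product: 25 allyl (R)-3-[3,4-bis(allyloxy)phenyl]-2-{[(E)-3-(3-(allyloxy)-4-{[(Z)-1-(3,4-bis(allyloxy)phenyl)-3-methoxy-3-oxoprop-1-en-2-yl]oxy}phenyl)acryloyl]oxy}propanoate
Conditions: N,N'-dicyclohexylcarbodiimide (1.2 equiv), DMAP (0.1 equiv), CH2Cl2, 0 °C to rt
Reagents that add atoms: none
Why: Steglich esterification acylates the secondary hydroxyl through the acylpyridinium species without touching the C–H of the stereocentre, so the R configuration is retained.

Step 16
Reactants: 25 allyl (R)-3-[3,4-bis(allyloxy)phenyl]-2-{[(E)-3-(3-(allyloxy)-4-{[(Z)-1-(3,4-bis(allyloxy)phenyl)-3-methoxy-3-oxoprop-1-en-2-yl]oxy}phenyl)acryloyl]oxy}propanoate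
Product: 26 (R)-3-(3,4-dihydroxyphenyl)-2-{[(E)-3-(4-{[(Z)-1-(3,4-dihydroxyphenyl)-3-methoxy-3-oxoprop-1-en-2-yl]oxy}-3-hydroxyphenyl)acryloyl]oxy}propanoic acid (CNP0242322.1)
Conditions: Pd(PPh3)4 (10 mol%), morpholine (15 equiv), THF, rt, argon, dark; dilute HCl to pH 3; Sephadex LH-20 or C18 (MeCN/H2O/0.1% HCO2H)
Reagents that add atoms: none
Why: Tsuji–Trost-type deallylation, in which zerovalent palladium ionises the allyl ester and the five aryl allyl ethers to π-allyl complexes that morpholine captures under neutral conditions that spare both alkenes, the methyl ester, the cinnamoyl ester and the stereocentre.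

**Compound list**
1 | 3,4-dihydroxybenzaldehyde | O=Cc1ccc(O)c(O)c1 | starting material
2 | 3,4-bis(allyloxy)benzaldehyde | C=CCOc1ccc(C=O)cc1OCC=C | intermediate
3 | N-acetylglycine | CC(=O)NCC(=O)O | starting material
4 | 3,4-diacetoxybenzaldehyde (aldehyde diacetate) | CC(=O)Oc1ccc(C=O)cc1OC(C)=O | intermediate
5 | 2-methyloxazol-5(4H)-one | CC1=NCC(=O)O1 | intermediate
6 | (Z)-4-(3,4-diacetoxybenzylidene)-2-methyloxazol-5(4H)-one | CC1=N/C(=C\c2ccc(OC(C)=O)c(OC(C)=O)c2)C(=O)O1 | intermediate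
7 | (Z)-2-acetamido-3-(3,4-dihydroxyphenyl)acrylic acid | CC(=O)N/C(=C\c1ccc(O)c(O)c1)C(=O)O | intermediate
8 | 3-(3,4-dihydroxyphenyl)-2-oxopropanoic acid | O=C(O)C(=O)Cc1ccc(O)c(O)c1 | intermediate
9 | (R)-3-(3,4-dihydroxyphenyl)-2-hydroxypropanoic acid | O=C(O)[C@H](O)Cc1ccc(O)c(O)c1 | intermediate
10 | allyl (R)-3-[3,4-bis(allyloxy)phenyl]-2-hydroxypropanoate | C=CCOC(=O)[C@H](O)Cc1ccc(OCC=C)c(OCC=C)c1 | intermediate
11 | 3-hydroxy-4-[(4-methoxybenzyl)oxy]benzaldehyde | COc1ccc(COc2ccc(C=O)cc2O)cc1 | intermediate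
12 | 3-(allyloxy)-4-[(4-methoxybenzyl)oxy]benzaldehyde | COc1ccc(COc2ccc(C=O)cc2OCC=C)cc1 | intermediate
13 | 3-(allyloxy)-4-hydroxybenzaldehyde | O=Cc1ccc(O)c(OCC=C)c1 | intermediate
14 | methyl bromoacetate | COC(=O)CBr | starting material
15 | methyl 2-[2-(allyloxy)-4-formylphenoxy]acetate | COC(=O)COc1ccc(C=O)cc1OCC=C | intermediate
16 | methyl 2-[2-(allyloxy)-4-(1,3-dioxolan-2-yl)phenoxy]acetate | COC(=O)COc1ccc(C2OCCO2)cc1OCC=C | intermediate
17 | lithium enolate of 16 | [Li+].COC([O-])=COc1ccc(C2OCCO2)cc1OCC=C | intermediate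
18 | methyl 2-[2-(allyloxy)-4-(1,3-dioxolan-2-yl)phenoxy]-3-[3,4-bis(allyloxy)phenyl]-3-hydroxypropanoate (syn/anti mixture, racemic) | COC(=O)C(Oc1ccc(C2OCCO2)cc1OCC=C)C(O)c1ccc(OCC=C)c(OCC=C)c1 | intermediate
19 | methyl 2-[2-(allyloxy)-4-(1,3-dioxolan-2-yl)phenoxy]-3-[3,4-bis(allyloxy)phenyl]-3-(methylsulfonyloxy)propanoate | COC(=O)C(Oc1ccc(C2OCCO2)cc1OCC=C)C(OS(C)(=O)=O)c1ccc(OCC=C)c(OCC=C)c1 | intermediate
20 | methyl (Z)-2-[2-(allyloxy)-4-(1,3-dioxolan-2-yl)phenoxy]-3-[3,4-bis(allyloxy)phenyl]acrylate | COC(=O)/C(=C/c1ccc(OCC=C)c(OCC=C)c1)Oc1ccc(C2OCCO2)cc1OCC=C | intermediate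
21 | methyl (Z)-2-[2-(allyloxy)-4-formylphenoxy]-3-[3,4-bis(allyloxy)phenyl]acrylate | COC(=O)/C(=C/c1ccc(OCC=C)c(OCC=C)c1)Oc1ccc(C=O)cc1OCC=C | intermediate
22 | malonic acid | OC(=O)CC(=O)O | starting material
23 | 2-[3-(allyloxy)-4-({(Z)-1-[3,4-bis(allyloxy)phenyl]-3-methoxy-3-oxoprop-1-en-2-yl}oxy)benzylidene]malonic acid | COC(=O)/C(=C/c1ccc(OCC=C)c(OCC=C)c1)Oc1ccc(C=C(C(=O)O)C(=O)O)cc1OCC=C | intermediate
24 | (E)-3-[3-(allyloxy)-4-({(Z)-1-[3,4-bis(allyloxy)phenyl]-3-methoxy-3-oxoprop-1-en-2-yl}oxy)phenyl]acrylic acid | COC(=O)/C(=C/c1ccc(OCC=C)c(OCC=C)c1)Oc1ccc(/C=C/C(=O)O)cc1OCC=C | intermediate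
25 | hexa-O-allyl precursor: allyl (R)-3-[3,4-bis(allyloxy)phenyl]-2-{[(E)-3-(3-(allyloxy)-4-{[(Z)-1-(3,4-bis(allyloxy)phenyl)-3-methoxy-3-oxoprop-1-en-2-yl]oxy}phenyl)acryloyl]oxy}propanoate | COC(=O)/C(=C/c1ccc(OCC=C)c(OCC=C)c1)Oc1ccc(/C=C/C(=O)O[C@H](Cc2ccc(OCC=C)c(OCC=C)c2)C(=O)OCC=C)cc1OCC=C | intermediate
26 | (R)-3-(3,4-dihydroxyphenyl)-2-{[(E)-3-(4-{[(Z)-1-(3,4-dihydroxyphenyl)-3-methoxy-3-oxoprop-1-en-2-yl]oxy}-3-hydroxyphenyl)acryloyl]oxy}propanoic acid | COC(=O)/C(=C/c1ccc(O)c(O)c1)Oc1ccc(/C=C/C(=O)O[C@H](Cc2ccc(O)c(O)c2)C(=O)O)cc1O | target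

**Summary**
Total step count: 16.
Longest linear sequence: 11 steps (steps 6 to 16, from 1 to 26). Steps 1 and 2 to 5 are side branches.

**Three steps most likely to fail**

Step 4 (enzymatic reduction: the catechol keto acid autoxidises and the enzyme may be inhibited at preparative concentration). The fallback sets out from 8 and comes back at 9, replacing the enzyme by rhodium-catalysed asymmetric hydrogenation of an enol ester. Keto acid 8 is esterified with MeOH/HCl to methyl 3-(3,4-dihydroxyphenyl)-2-oxopropanoate F1. F1 is peracetylated with Ac2O/pyridine/DMAP to the enol acetate methyl (Z)-2-acetoxy-3-(3,4-diacetoxyphenyl)acrylate F2. F2 is hydrogenated with [Rh(cod)((R,R)-Et-DuPhos)]OTf (1 mol%) under H2 (4 bar) in MeOH to methyl (R)-2-acetoxy-3-(3,4-diacetoxyphenyl)propanoate F3. The ligand antipode that gives R is confirmed by chiral HPLC. F3 is hydrolysed with 2 M HCl at reflux under N2 to give 9.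

Step 11 (LDA aldol: the aryloxyacetate enolate can self-condense and the aldolate can revert). The fallback sets out from 16 and comes back at 20, replacing aldol/elimination by an olefination. Ester 16 is deprotonated with LiN(iPr)2 (2.2 equiv) in THF at −78 °C and treated with ClP(O)(OEt)2. O-Phosphorylation and base-induced 1,3-phosphoryl shift to carbon give methyl 2-[2-(allyloxy)-4-(1,3-dioxolan-2-yl)phenoxy]-2-(diethoxyphosphoryl)acetate F4. Horner–Wadsworth–Emmons reaction of F4 with aldehyde 2 (LiCl, DBU, MeCN, rt) places the ester trans to the β-aryl group and gives 20. Any minor E isomer is removed by chromatography.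

Step 16 (sixfold deallylation: incomplete cleavage of the aryl allyl ethers, amine side reactions, air-sensitive product). The fallback sets out from 25 and comes back at 26, cleaving the ethers by isomerisation and hydrolysis instead of π-allyl transfer. The allyl ester alone is removed with Pd(PPh3)4 (2 mol%) and morpholine (1.1 equiv) in THF at 0 °C to give the penta-O-allyl acid F5. F5 is isomerised with H2-activated [Ir(cod)(PMePh2)2]PF6 (5 mol%) in THF at rt to the penta[(E)-prop-1-enyl] ether acid F6. The enol ethers of F6 are hydrolysed with 0.2 M HCl in acetone/water at rt under argon to give 26.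

**Further compounds**
F1 | step 4 | methyl 3-(3,4-dihydroxyphenyl)-2-oxopropanoate | COC(=O)C(=O)Cc1ccc(O)c(O)c1
F2 | step 4 | methyl (Z)-2-acetoxy-3-(3,4-diacetoxyphenyl)acrylate | COC(=O)/C(OC(C)=O)=C/c1ccc(OC(C)=O)c(OC(C)=O)c1
F3 | step 4 | methyl (R)-2-acetoxy-3-(3,4-diacetoxyphenyl)propanoate | COC(=O)[C@H](OC(C)=O)Cc1ccc(OC(C)=O)c(OC(C)=O)c1
F4 | step 11 | methyl 2-[2-(allyloxy)-4-(1,3-dioxolan-2-yl)phenoxy]-2-(diethoxyphosphoryl)acetate | CCOP(=O)(OCC)C(Oc1ccc(C2OCCO2)cc1OCC=C)C(=O)OC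
F5 | step 16 | (R)-3-[3,4-bis(allyloxy)phenyl]-2-{[(E)-3-(3-(allyloxy)-4-{[(Z)-1-(3,4-bis(allyloxy)phenyl)-3-methoxy-3-oxoprop-1-en-2-yl]oxy}phenyl)acryloyl]oxy}propanoic acid | COC(=O)/C(=C/c1ccc(OCC=C)c(OCC=C)c1)Oc1ccc(/C=C/C(=O)O[C@H](Cc2ccc(OCC=C)c(OCC=C)c2)C(=O)O)cc1OCC=C
F6 | step 16 | (R)-3-{3,4-bis[(E)-prop-1-enyloxy]phenyl}-2-{[(E)-3-(3-[(E)-prop-1-enyloxy]-4-{[(Z)-1-(3,4-bis[(E)-prop-1-enyloxy]phenyl)-3-methoxy-3-oxoprop-1-en-2-yl]oxy}phenyl)acryloyl]oxy}propanoic acid | COC(=O)/C(=C/c1ccc(O/C=C/C)c(O/C=C/C)c1)Oc1ccc(/C=C/C(=O)O[C@H](Cc2ccc(O/C=C/C)c(O/C=C/C)c2)C(=O)O)cc1O/C=C/C
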